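Numbering: flavan numbering (O1, C2–C4, C4a, C5–C8, C8a). Ring A is the central arene, ring C the pyran, and Cα the side-chain methine on C6.
Cuts: with the four phenols masked as benzyl ethers, ring C is cut at C4–C4a and at C8a–O1. The side chain is cut at its CH2–aryl bond and at the Cα–(4-oxyphenyl) bond.
Enabling feature: the piece O1–C2–C3–C4 that drops out of ring C is the complete ring of a 2-aryloxetane. C8a and C4a are neighbours on ring A, so an iodide at C8a beside a free C4a–H is the ipso/ortho pair that palladium/norbornene catalysis functionalises in one pass.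
Forward order: a coumarin is made, arylated at C4, opened, joined to the third arene, deoxygenated and changed from bromide to iodide. The oxetane is built in parallel from an acetophenone, ring C is closed in the penultimate step, and global debenzylation follows.
Stereochemistry: Cα (R) comes from a rhodium/(R)-SEGPHOS conjugate arylation and C2 (S) from a ruthenium/(R)-SEGPHOS hydrogenation of a β-keto ester. Neither centre is disturbed later, because the oxetane C2–O bond is never broken.

Key step: step 16

Assumption: 1-butylbicyclo[2.2.1]hept-2-ene, the bridgehead-substituted norbornene mediator of step 16, is counted as an auxiliary reagent at hand, since it returns unchanged and gives no atom to the product.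

Step 1
Reactants: 1 4-bromo-2-hydroxybenzaldehyde
Product: 3 7-bromocoumarin, via ethyl hydroxycinnamate 2 (not isolated)
Conditions: Ph3P=CHCO2Et (1.2 equiv), PhNEt2, reflux
Reagents that add atoms: ethyl (triphenylphosphoranylidene)acetate, CCOC(=O)C=P(c1ccccc1)(c1ccccc1)c1ccccc1
Why: Wittig olefination gives the cinnamate, which at this temperature isomerises from E to Z and lactonises onto the free phenol, a standard one-flask coumarin synthesis that leaves the aryl bromide alone.

Step 2
Reactants: 3 7-bromocoumarin; 4 4-(benzyloxy)phenylboronic acid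
Product: 5 (R)-4-[4-(benzyloxy)phenyl]-7-bromochroman-2-one
Conditions: 4 (excess), Rh(acac)(C2H4)2 (3 mol%), (R)-SEGPHOS (3.3 mol%), 1,4-dioxane/H2O 10:1, 60 °C
Reagents that add atoms: none
Why: Hayashi–Miyaura asymmetric 1,4-addition of an arylboronic acid to a coumarin, a substrate class on which SEGPHOS is highly selective; the (R)-ligand should deliver the aryl group to the face that makes C4 (the future Cα) R, and the monovalent rhodium catalyst does not insert into the C–Br bond.

Step 3
Reactants: 5 (R)-4-[4-(benzyloxy)phenyl]-7-bromochroman-2-one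
Product: 7 methyl (R)-3-[2-(benzyloxy)-4-bromophenyl]-3-[4-(benzyloxy)phenyl]propanoate, via phenol methyl ester 6 (not isolated)
Conditions: K2CO3, BnBr, MeOH/acetone 1:1, reflux
Reagents that add atoms: methanol, CO; benzyl bromide, BrCc1ccccc1
Why: Base-mediated methanolysis of the dihydrocoumarin frees a phenoxide that is trapped at once by Williamson etherification, so relactonisation is shut off, and the Cα–H bond is far too weakly acidic to be affected.

Step 4
Reactants: 7 methyl (R)-3-[2-(benzyloxy)-4-bromophenyl]-3-[4-(benzyloxy)phenyl]propanoate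
Product: 8 (R)-3-[2-(benzyloxy)-4-bromophenyl]-3-[4-(benzyloxy)phenyl]propanal
Conditions: i-Bu2AlH (1.1 equiv), CH2Cl2, −78 °C
Reagents that add atoms: none
Why: Partial hydride reduction of a methyl ester stops at the tetrahedral aluminium hemiacetal at low temperature and should release the aldehyde only on work-up.

Step 5
Reactants: 9 4-bromo-3-methoxyphenol
Product: 10 4-(benzyloxy)-1-bromo-2-methoxybenzene
Conditions: BnBr, K2CO3, acetone, reflux
Reagents that add atoms: benzyl bromide, BrCc1ccccc1
Why: Williamson ether synthesis on a simple phenol.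

Step 6
Reactants: 10 4-(benzyloxy)-1-bromo-2-methoxybenzene; 8 (R)-3-[2-(benzyloxy)-4-bromophenyl]-3-[4-(benzyloxy)phenyl]propanal
Product: 12 (3R)-3-[2-(benzyloxy)-4-bromophenyl]-1-[4-(benzyloxy)-2-methoxyphenyl]-3-[4-(benzyloxy)phenyl]propan-1-ol as both C1 epimers, via arylmagnesium bromide 11 (not isolated)
Conditions: 10, Mg, THF, 45 °C; then 8, THF, −20 to 0 °C
Reagents that add atoms: none
Why: Grignard formation and 1,2-addition to the aldehyde, which is much faster than any exchange with the aryl bromide of 8; the new carbinol centre needs no control because the next step removes it.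

Step 7
Reactants: 12 (3R)-3-[2-(benzyloxy)-4-bromophenyl]-1-[4-(benzyloxy)-2-methoxyphenyl]-3-[4-(benzyloxy)phenyl]propan-1-ol
Product: 13 2-(benzyloxy)-1-{(1R)-3-[4-(benzyloxy)-2-methoxyphenyl]-1-[4-(benzyloxy)phenyl]propyl}-4-bromobenzene
Conditions: Et3SiH (3 equiv), CF3CO2H (5 equiv), CH2Cl2, −10 to 0 °C
Reagents that add atoms: none
Why: Ionic hydrogenation, in which the carbinol ionises readily because the cation is stabilised by the para-benzyloxy and ortho-methoxy groups and is then reduced by excess silane, while aryl benzyl ethers, the C–Br bond and Cα should persist in cold dilute acid.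

Step 8
Reactants: 13 2-(benzyloxy)-1-{(1R)-3-[4-(benzyloxy)-2-methoxyphenyl]-1-[4-(benzyloxy)phenyl]propyl}-4-bromobenzene
Product: 14 2-(benzyloxy)-1-{(1R)-3-[4-(benzyloxy)-2-methoxyphenyl]-1-[4-(benzyloxy)phenyl]propyl}-4-iodobenzene
Conditions: CuI (10 mol%), NaI (2 equiv), trans-N,N'-dimethylcyclohexane-1,2-diamine (20 mol%), 1,4-dioxane, 110 °C
Reagents that add atoms: sodium iodide, [Na+].[I-]
Why: Copper-catalysed aromatic Finkelstein reaction, driven by the low solubility of NaBr in dioxane and inert toward ethers and the benzylic methine.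

Step 9
Reactants: 15 2',5'-dihydroxyacetophenone
Product: 16 5'-(benzyloxy)-2'-hydroxyacetophenone
Conditions: BnBr (1.0 equiv), K2CO3 (1.1 equiv), acetone, reflux
Reagents that add atoms: benzyl bromide, BrCc1ccccc1
Why: Williamson etherification selective for the 5'-hydroxyl, because the 2'-hydroxyl is held in a hydrogen bond to the ketone and is the poorer nucleophile.

Step 10
Reactants: 16 5'-(benzyloxy)-2'-hydroxyacetophenone
Product: 17 5'-(benzyloxy)-2'-methoxyacetophenone
Conditions: MeI, K2CO3, DMF, 40 °C
Reagents that add atoms: iodomethane, CI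
Why: Williamson methylation of the remaining chelated phenol, which reacts once a polar aprotic solvent and a small electrophile are used.

Step 11
Reactants: 17 5'-(benzyloxy)-2'-methoxyacetophenone
Product: 18 methyl 3-[5-(benzyloxy)-2-methoxyphenyl]-3-oxopropanoate
Conditions: NaH (2.2 equiv), (MeO)2CO, THF, reflux; then aq HCl
Reagents that add atoms: dimethyl carbonate, COC(=O)OC
Why: Crossed Claisen condensation of the ketone enolate with dimethyl carbonate, pulled forward by deprotonation of the β-keto ester; it adds the carbon that becomes C4.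

Step 12
Reactants: 18 methyl 3-[5-(benzyloxy)-2-methoxyphenyl]-3-oxopropanoate
Product: 19 methyl (S)-3-[5-(benzyloxy)-2-methoxyphenyl]-3-hydroxypropanoate
Conditions: [RuCl(p-cymene)((R)-SEGPHOS)]Cl (0.5 mol%), H2 (30 bar), MeOH, 60 °C
Reagents that add atoms: none
Why: Noyori asymmetric hydrogenation of a β-keto ester, in which chelation of the keto and ester oxygens to ruthenium fixes the face of hydride delivery; by analogy with benzoylacetates the (R)-diphosphine should give the S carbinol, and the homogeneous catalyst does not cleave the benzyl ether.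

Step 13
Reactants: 19 methyl (S)-3-[5-(benzyloxy)-2-methoxyphenyl]-3-hydroxypropanoate
Product: 20 (S)-1-[5-(benzyloxy)-2-methoxyphenyl]propane-1,3-diol
Conditions: LiAlH4, THF, 0 °C
Reagents that add atoms: none
Why: Hydride reduction of the ester to the primary alcohol, which does not involve the carbinol stereocentre.

Step 14
Reactants: 20 (S)-1-[5-(benzyloxy)-2-methoxyphenyl]propane-1,3-diol
Product: 21 (S)-3-[5-(benzyloxy)-2-methoxyphenyl]-3-hydroxypropyl 4-methylbenzenesulfonate
Conditions: TsCl (1.05 equiv), Et3N, DMAP (cat.), CH2Cl2, 0 °C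
Reagents that add atoms: 4-toluenesulfonyl chloride, Cc1ccc(cc1)S(Cl)(=O)=O
Why: Selective sulfonylation of the primary over the hindered secondary benzylic hydroxyl; the monotosylate is isolated and purified because any benzylic sulfonate would lead by inversion to the enantiomeric oxetane.

Step 15
Reactants: 21 (S)-3-[5-(benzyloxy)-2-methoxyphenyl]-3-hydroxypropyl 4-methylbenzenesulfonate
Product: 22 (S)-2-[5-(benzyloxy)-2-methoxyphenyl]oxetane
Conditions: KOt-Bu (1.2 equiv), THF, 0 °C to rt
Reagents that add atoms: none
Why: Intramolecular Williamson etherification (4-exo-tet), in which the secondary alkoxide displaces the primary tosylate, so the C–O bond at the stereocentre is kept and the oxetane is S.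

Step 16
Reactants: 14 2-(benzyloxy)-1-{(1R)-3-[4-(benzyloxy)-2-methoxyphenyl]-1-[4-(benzyloxy)phenyl]propyl}-4-iodobenzene; 22 (S)-2-[5-(benzyloxy)-2-methoxyphenyl]oxetane
Product: 23 (2S)-7-(benzyloxy)-2-[5-(benzyloxy)-2-methoxyphenyl]-6-{(1R)-3-[4-(benzyloxy)-2-methoxyphenyl]-1-[4-(benzyloxy)phenyl]propyl}chroman
Conditions: 22 (1.5 equiv), Pd(OAc)2 (10 mol%), RuPhos (20 mol%), 1-butylnorbornene (1.5 equiv), Cs2CO3 (2.5 equiv), 1,4-dioxane, 100 °C
Reagents that add atoms: none
Why: Proposed new method: zerovalent palladium inserts into the C8a–I bond of 14, the norbornene inserts into the aryl–palladium bond, and carbonate-assisted metalation of the neighbouring C4a–H closes an aryl–norbornyl palladacycle whose electron-rich divalent palladium should open 22 by SN2-type oxidative addition at the unsubstituted ring CH2 (the future C4), aided by ring strain close to that of an epoxide and by Cs+ on the oxygen, after which reductive elimination from tetravalent palladium forms C4–C4a. The bridgehead butyl group supplies the steric pressure that a second ortho substituent would normally give, so the norbornene is released by β-carbon elimination, the freed C2 alkoxide binds the palladium now back on C8a, and RuPhos should favour C8a–O1 reductive elimination from the seven-membered palladacycle over β-hydride loss; ring C thus closes by intramolecular aryl etherification, the whole being a (4+2) annulation of O1–C2–C3–C4 onto C4a–C8a. The closest known reaction types are the palladium/norbornene (Catellani) annulation of aryl iodides with epoxides to 2,3-dihydrobenzofurans, which transfers the epoxide configuration unchanged, and the palladium-catalysed cyclisation of 3-(2-halophenyl)propanols bearing a secondary carbinol to chromans; an oxetane has not yet been shown in the role of the electrophile. No stereocentre is formed: the C2–O1 and C2–H bonds of 22 stay intact, so the S configuration passes into 23, and the Cα–H bond is remote and too weakly acidic for Cs2CO3. The step needs C4a over C8, one alkylation only, and CH2 over the benzylic carbon of the oxetane: the 7-benzyloxy group flanks and shields C8, the modified norbornene departs before C8–H can be metalated, and the bulky palladacycle under non-acidic conditions can reach only the unhindered CH2.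

Step 17
Reactants: 23 (2S)-7-(benzyloxy)-2-[5-(benzyloxy)-2-methoxyphenyl]-6-{(1R)-3-[4-(benzyloxy)-2-methoxyphenyl]-1-[4-(benzyloxy)phenyl]propyl}chroman
Product: 24 (2S)-6-[(1R)-3-(4-hydroxy-2-methoxyphenyl)-1-(4-hydroxyphenyl)propyl]-2-(5-hydroxy-2-methoxyphenyl)chroman-7-ol
Conditions: H2 (1 atm), 10% Pd/C, EtOAc/MeOH, rt
Reagents that add atoms: none
Why: Catalytic hydrogenolysis of four aryl benzyl ethers, whose unhindered primary benzyl–oxygen bonds are cleaved far faster than the hindered cyclic C2–O1 bond, so the reaction is stopped after four equivalents of hydrogen and the methyl ethers and both stereocentres remain.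

Compound list
1 | 4-bromo-2-hydroxybenzaldehyde | O=Cc1ccc(Br)cc1O | starting material
2 | ethyl (E)-3-(4-bromo-2-hydroxyphenyl)prop-2-enoate (not isolated) | CCOC(=O)/C=C/c1ccc(Br)cc1O | intermediate
3 | 7-bromocoumarin (7-bromo-2H-chromen-2-one) | O=c1ccc2ccc(Br)cc2o1 | intermediate
4 | 4-(benzyloxy)phenylboronic acid | OB(O)c1ccc(OCc2ccccc2)cc1 | starting material
5 | (R)-4-[4-(benzyloxy)phenyl]-7-bromochroman-2-one | O=C1C[C@H](c2ccc(OCc3ccccc3)cc2)c2ccc(Br)cc2O1 | intermediate
6 | methyl (R)-3-[4-(benzyloxy)phenyl]-3-(4-bromo-2-hydroxyphenyl)propanoate (not isolated) | COC(=O)C[C@H](c1ccc(OCc2ccccc2)cc1)c1ccc(Br)cc1O | intermediate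
7 | methyl (R)-3-[2-(benzyloxy)-4-bromophenyl]-3-[4-(benzyloxy)phenyl]propanoate | COC(=O)C[C@H](c1ccc(OCc2ccccc2)cc1)c1ccc(Br)cc1OCc1ccccc1 | intermediate
8 | (R)-3-[2-(benzyloxy)-4-bromophenyl]-3-[4-(benzyloxy)phenyl]propanal | O=CC[C@H](c1ccc(OCc2ccccc2)cc1)c1ccc(Br)cc1OCc1ccccc1 | intermediate
9 | 4-bromo-3-methoxyphenol | COc1cc(O)ccc1Br | starting material
10 | 4-(benzyloxy)-1-bromo-2-methoxybenzene | COc1cc(OCc2ccccc2)ccc1Br | intermediate
11 | [4-(benzyloxy)-2-methoxyphenyl]magnesium bromide (not isolated) | COc1cc(OCc2ccccc2)ccc1[Mg]Br | intermediate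
12 | (3R)-3-[2-(benzyloxy)-4-bromophenyl]-1-[4-(benzyloxy)-2-methoxyphenyl]-3-[4-(benzyloxy)phenyl]propan-1-ol, both C1 epimers | COc1cc(OCc2ccccc2)ccc1C(O)C[C@H](c1ccc(OCc2ccccc2)cc1)c1ccc(Br)cc1OCc1ccccc1 | intermediate
13 | 2-(benzyloxy)-1-{(1R)-3-[4-(benzyloxy)-2-methoxyphenyl]-1-[4-(benzyloxy)phenyl]propyl}-4-bromobenzene | COc1cc(OCc2ccccc2)ccc1CC[C@H](c1ccc(OCc2ccccc2)cc1)c1ccc(Br)cc1OCc1ccccc1 | intermediate
14 | 2-(benzyloxy)-1-{(1R)-3-[4-(benzyloxy)-2-methoxyphenyl]-1-[4-(benzyloxy)phenyl]propyl}-4-iodobenzene | COc1cc(OCc2ccccc2)ccc1CC[C@H](c1ccc(OCc2ccccc2)cc1)c1ccc(I)cc1OCc1ccccc1 | intermediate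
15 | 2',5'-dihydroxyacetophenone | CC(=O)c1cc(O)ccc1O | starting material
16 | 5'-(benzyloxy)-2'-hydroxyacetophenone | CC(=O)c1cc(OCc2ccccc2)ccc1O | intermediate
17 | 5'-(benzyloxy)-2'-methoxyacetophenone | CC(=O)c1cc(OCc2ccccc2)ccc1OC | intermediate
18 | methyl 3-[5-(benzyloxy)-2-methoxyphenyl]-3-oxopropanoate | COC(=O)CC(=O)c1cc(OCc2ccccc2)ccc1OC | intermediate
19 | methyl (S)-3-[5-(benzyloxy)-2-methoxyphenyl]-3-hydroxypropanoate | O[C@H](c1cc(OCc2ccccc2)ccc1OC)CC(=O)OC | intermediate
20 | (S)-1-[5-(benzyloxy)-2-methoxyphenyl]propane-1,3-diol | O[C@H](c1cc(OCc2ccccc2)ccc1OC)CCO | intermediate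
21 | (S)-3-[5-(benzyloxy)-2-methoxyphenyl]-3-hydroxypropyl 4-methylbenzenesulfonate | O[C@H](c1cc(OCc2ccccc2)ccc1OC)CCOS(=O)(=O)c1ccc(C)cc1 | intermediate
22 | (S)-2-[5-(benzyloxy)-2-methoxyphenyl]oxetane | O1[C@H](c2cc(OCc3ccccc3)ccc2OC)CC1 | intermediate
23 | (2S)-7-(benzyloxy)-2-[5-(benzyloxy)-2-methoxyphenyl]-6-{(1R)-3-[4-(benzyloxy)-2-methoxyphenyl]-1-[4-(benzyloxy)phenyl]propyl}chroman | COc1cc(OCc2ccccc2)ccc1CC[C@H](c1ccc(OCc2ccccc2)cc1)c1cc2c(cc1OCc1ccccc1)O[C@H](c1cc(OCc3ccccc3)ccc1OC)CC2 | intermediate
24 | (2S)-6-[(1R)-3-(4-hydroxy-2-methoxyphenyl)-1-(4-hydroxyphenyl)propyl]-2-(5-hydroxy-2-methoxyphenyl)chroman-7-ol (CNP0239474.1) | COc1cc(O)ccc1CC[C@H](c1ccc(O)cc1)c1cc2c(cc1O)O[C@H](c1cc(O)ccc1OC)CC2 | target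

Total step count: 17.
Longest linear sequence: 9 steps (1 → 3 → 5 → 7 → 8 → 12 → 13 → 14 → 23 → 24). The oxetane branch 15 → 22 → 23 → 24 is also 9 steps.

Steps most likely to fail

Step 16 (proposed new method). Four things could go wrong.
- The palladacycle may open the oxetane too slowly and decay first by carbon–carbon reductive elimination that retains the norbornene.
- The palladium alkoxide may lose β-hydride before the C–O bond forms.
- C8–H may be metalated after the first alkylation.
- Reversible opening at the benzylic carbon may erode the C2 configuration.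

The fallback uses only known chemistry, sets out from 14 and 17, and comes back at 23. Hydroxylation of 14 (CuI, 1,10-phenanthroline, KOH, DMSO/H2O) gives the C8a-phenol F1. Casnati–Skattebøl ortho-formylation (MgCl2, Et3N, paraformaldehyde, MeCN) acts only on the free phenol and prefers the open position para to the benzyloxy group, giving the C4a-salicylaldehyde F2. Claisen–Schmidt condensation with 17 (KOH, EtOH) gives the 2-hydroxychalcone F3. Asymmetric transfer hydrogenation with RuCl(p-cymene)[(R,R)-TsDPEN] and HCO2Na reduces first the C=C and then the C=O bond to the (R)-diarylpropanol F4. Intramolecular Mitsunobu etherification (PPh3, DIAD, THF) then closes ring C with inversion to the 2S flavan 23.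

Step 7. The stabilised benzylic cation may be intercepted by a neighbouring arene or by the ortho-benzyloxy oxygen before hydride transfer, or the acid may strip benzyl groups. The fallback sets out from 12 and comes back at 13, and it avoids both acid and hydride capture. Mesylation and elimination under basic conditions (MsCl, Et3N, then DBU, CH2Cl2) gives the (E)-styrene F5. Diimide generated from TsNHNH2 and NaOAc in refluxing THF/H2O then saturates the alkene without touching the C–Br bond or the benzyl ethers.

Step 12. Facial selectivity may be poor if the ortho-methoxy oxygen competes with the ester carbonyl for ruthenium. The fallback sets out from 18 and comes back at 19, replacing asymmetric catalysis by kinetic resolution. NaBH4 in MeOH at 0 °C gives the racemic β-hydroxy ester F6. Lipase-catalysed transesterification (Burkholderia cepacia lipase, vinyl acetate, MTBE) should, by the usual empirical rule for secondary carbinols, acylate the R enantiomer to the (R)-acetate F7. The S alcohol 19 is left unreacted and is separated by chromatography.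

Further compounds
F1 | step 16 | C8a-phenol, 3-(benzyloxy)-4-{(1R)-3-[4-(benzyloxy)-2-methoxyphenyl]-1-[4-(benzyloxy)phenyl]propyl}phenol | COc1cc(OCc2ccccc2)ccc1CC[C@H](c1ccc(OCc2ccccc2)cc1)c1ccc(O)cc1OCc1ccccc1
F2 | step 16 | C4a-salicylaldehyde, 4-(benzyloxy)-5-{(1R)-3-[4-(benzyloxy)-2-methoxyphenyl]-1-[4-(benzyloxy)phenyl]propyl}-2-hydroxybenzaldehyde | COc1cc(OCc2ccccc2)ccc1CC[C@H](c1ccc(OCc2ccccc2)cc1)c1cc(C=O)c(O)cc1OCc1ccccc1
F3 | step 16 | 2-hydroxychalcone, (E)-3-[4-(benzyloxy)-5-{(1R)-3-[4-(benzyloxy)-2-methoxyphenyl]-1-[4-(benzyloxy)phenyl]propyl}-2-hydroxyphenyl]-1-[5-(benzyloxy)-2-methoxyphenyl]prop-2-en-1-one | COc1cc(OCc2ccccc2)ccc1CC[C@H](c1ccc(OCc2ccccc2)cc1)c1cc(/C=C/C(=O)c2cc(OCc3ccccc3)ccc2OC)c(O)cc1OCc1ccccc1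
F4 | step 16 | (R)-diarylpropanol, 5-(benzyloxy)-2-{(3R)-3-[5-(benzyloxy)-2-methoxyphenyl]-3-hydroxypropyl}-4-{(1R)-3-[4-(benzyloxy)-2-methoxyphenyl]-1-[4-(benzyloxy)phenyl]propyl}phenol | COc1cc(OCc2ccccc2)ccc1CC[C@H](c1ccc(OCc2ccccc2)cc1)c1cc(CC[C@@H](O)c2cc(OCc3ccccc3)ccc2OC)c(O)cc1OCc1ccccc1
F5 | step 7 | (E)-styrene, 2-(benzyloxy)-1-{(1R,2E)-3-[4-(benzyloxy)-2-methoxyphenyl]-1-[4-(benzyloxy)phenyl]prop-2-en-1-yl}-4-bromobenzene | COc1cc(OCc2ccccc2)ccc1/C=C/[C@H](c1ccc(OCc2ccccc2)cc1)c1ccc(Br)cc1OCc1ccccc1
F6 | step 12 | racemic β-hydroxy ester, methyl 3-[5-(benzyloxy)-2-methoxyphenyl]-3-hydroxypropanoate | COC(=O)CC(O)c1cc(OCc2ccccc2)ccc1OC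
F7 | step 12 | (R)-acetate, methyl (R)-3-acetoxy-3-[5-(benzyloxy)-2-methoxyphenyl]propanoate | COC(=O)C[C@@H](OC(C)=O)c1cc(OCc2ccccc2)ccc1OC
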